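**Retrosynthetic overview**
1. Both seven-membered ether rings are closed last, in one operation from hydroxy aldehyde 19: intramolecular oxa-Michael addition of the C4 tertiary hydroxyl (C9–O bond) followed by intramolecular Horner–Wadsworth–Emmons closure (C1=C10).
2. 19 comes from the alkylidene phosphonoacetate 18 by ozonolysis of the prenyl group; 18 comes from aldehyde 16 and trimethyl phosphonoacetate 17 (Knoevenagel condensation).
3. The epoxy ester is installed on C6 of diol 14 by Mitsunobu inversion with acid 13 (fragment C, from tiglyl alcohol).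
4. 14 is assembled by zinc Barbier allylation (C6–C7) of hydroxy aldehyde 4 (fragment A, from geraniol) with bromomethyl butenolide 10 (fragment B, from (R)-glycidol).
5. Ring order: lactone ring first (RCM, in 10), then the oxepane and oxepene rings together in the final step.

Assumption: carbons are labelled germacrane-style (C4 = methyl-bearing ether carbon, C5 = CH2, C6 = acyloxy carbon, C7/C8 = lactone ring fusion with C8–O, C9 = second ether carbon, C10 = carbon bearing CO2Me, C1 = vinylic CH, C11–C13 = methylene-lactone carbons); the target is then (4S,6R,7R,8S,9R) with a (2S,3R)-epoxy ester.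

**Step 1**
Reactants: 1 geraniol
Product: 2 (2S,3S)-2,3-epoxygeraniol
Conditions: Ti(OiPr)4 (5 mol %), L-(+)-diethyl tartrate (6 mol %), t-BuOOH, 4 Å molecular sieves, CH2Cl2, −20 °C
Reagents that add atoms: tert-butyl hydroperoxide, CC(C)(C)OO
Why: Sharpless asymmetric epoxidation of the allylic alcohol; the L-(+)-tartrate catalyst delivers oxygen to the face that gives the (2S,3S)-epoxide, which fixes the future C4 ether carbon.

**Step 2**
Reactants: 2 (2S,3S)-2,3-epoxygeraniol
Product: 3 (3S)-3,7-dimethyloct-6-ene-1,3-diol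
Conditions: NaAlH2(OCH2CH2OCH3)2, THF, 0 °C
Reagents that add atoms: none
Why: Hydroxyl-directed reductive epoxide opening; the alkoxyaluminate delivers hydride intramolecularly to C2, giving the 1,3-diol, and the tertiary C–O bond is untouched so C4 keeps its configuration.

**Step 3**
Reactants: 3 (3S)-3,7-dimethyloct-6-ene-1,3-diol
Product: 4 (3S)-3-hydroxy-3,7-dimethyloct-6-enal
Conditions: TEMPO (10 mol %), PhI(OAc)2, CH2Cl2, rt; used crude
Reagents that add atoms: none
Why: Oxoammonium (TEMPO) oxidation is selective for the primary alcohol, the tertiary alcohol cannot be oxidized, and no lactol can form from a 1,3-relationship.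

**Step 4**
Reactants: 5 (R)-glycidol
Product: 6 triethyl{[(2S)-oxiran-2-yl]methoxy}silane
Conditions: Et3SiCl, imidazole, CH2Cl2, 0 °C
Reagents that add atoms: chlorotriethylsilane, CC[Si](Cl)(CC)CC
Why: Standard O-silylation; the stereocentre is untouched (the descriptor changes only through CIP priorities).

**Step 5**
Reactants: 6 triethyl{[(2S)-oxiran-2-yl]methoxy}silane
Product: 7 (2S)-1-[(triethylsilyl)oxy]but-3-en-2-ol
Conditions: Me3S+ I− (3 equiv), n-BuLi, THF, −10 °C → rt
Reagents that add atoms: trimethylsulfonium iodide, C[S+](C)C.[I-]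
Why: One-carbon homologation of a terminal epoxide to an allylic alcohol with dimethylsulfonium methylide (ylide opening at the CH2 terminus, then elimination of Me2S); the carbinol C–O bond is not broken, so the future C8 is retained.

**Step 6**
Reactants: 7 (2S)-1-[(triethylsilyl)oxy]but-3-en-2-ol; 8 2-(bromomethyl)prop-2-enoic acid
Product: 9 (2S)-1-[(triethylsilyl)oxy]but-3-en-2-yl 2-(bromomethyl)prop-2-enoate
Conditions: DCC, DMAP (5 mol %), CH2Cl2, 0 °C
Reagents that add atoms: none
Why: Steglich esterification with retention at the carbinol; any reversible SN2′ addition of DMAP to the bromomethyl acrylate is non-destructive at low loading and temperature.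

**Step 7**
Reactants: 9 (2S)-1-[(triethylsilyl)oxy]but-3-en-2-yl 2-(bromomethyl)prop-2-enoate
Product: 10 (5S)-3-(bromomethyl)-5-{[(triethylsilyl)oxy]methyl}furan-2(5H)-one
Conditions: second-generation Hoveyda–Grubbs catalyst (5 mol %), toluene, 80 °C
Reagents that add atoms: none
Why: Ring-closing metathesis of an allylic 2-substituted acrylate gives the α-substituted butenolide with loss of ethene; the stereocentre is not involved.

**Step 8**
Reactants: 11 tiglyl alcohol ((2E)-2-methylbut-2-en-1-ol)
Product: 12 [(2R,3R)-2,3-dimethyloxiran-2-yl]methanol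
Conditions: Ti(OiPr)4 (10 mol %), D-(−)-diethyl tartrate (12 mol %), t-BuOOH, 4 Å molecular sieves, CH2Cl2, −20 °C
Reagents that add atoms: tert-butyl hydroperoxide, CC(C)(C)OO
Why: Sharpless asymmetric epoxidation; the D-(−)-tartrate catalyst gives the (2R,3R)-epoxy alcohol, which sets both side-chain stereocentres (cis methyls from the E-alkene).

**Step 9**
Reactants: 12 [(2R,3R)-2,3-dimethyloxiran-2-yl]methanol
Product: 13 (2S,3R)-2,3-dimethyloxirane-2-carboxylic acid
Conditions: RuCl3 (2 mol %), NaIO4, CCl4/MeCN/H2O, rt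
Reagents that add atoms: sodium periodate, [Na+].[O-]I(=O)(=O)=O
Why: Catalytic RuO4 oxidation of the primary alcohol to the acid leaves the epoxide intact; the geometry is unchanged and the C2 descriptor becomes S only by CIP priority.

**Step 10**
Reactants: 4 (3S)-3-hydroxy-3,7-dimethyloct-6-enal; 10 (5S)-3-(bromomethyl)-5-{[(triethylsilyl)oxy]methyl}furan-2(5H)-one
Product: 14 (4R,5S)-4-[(1S,3S)-1,3-dihydroxy-3,7-dimethyloct-6-en-1-yl]-3-methylidene-5-{[(triethylsilyl)oxy]methyl}oxolan-2-one
Conditions: Zn dust, THF/sat. aq. NH4Cl (4:1), 0 °C → rt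
Reagents that add atoms: none
Why: Barbier-type allylation with allylic transposition (SE2′) through a closed chair transition state; the aldehyde adds to C7 anti to the C8 silyloxymethyl group (trans lactone), and the ring-locked E-type γ-substituent sits equatorial so the anti adduct (6S) is expected under reagent control, the quaternary C4 carbinol giving no useful 1,3-induction.

**Step 11**
Reactants: 14 (4R,5S)-4-[(1S,3S)-1,3-dihydroxy-3,7-dimethyloct-6-en-1-yl]-3-methylidene-5-{[(triethylsilyl)oxy]methyl}oxolan-2-one; 13 (2S,3R)-2,3-dimethyloxirane-2-carboxylic acid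
Product: 15 (1R,3S)-3-hydroxy-3,7-dimethyl-1-[(2S,3R)-4-methylidene-5-oxo-2-{[(triethylsilyl)oxy]methyl}oxolan-3-yl]oct-6-en-1-yl (2S,3R)-2,3-dimethyloxirane-2-carboxylate
Conditions: PPh3, DIAD, toluene, 0 °C → rt
Reagents that add atoms: none
Why: Mitsunobu esterification (SN2, inversion) turns the (6S) secondary alcohol into the required (6R) ester; the tertiary C4 hydroxyl is not displaced and the epoxy acid is acidic enough for a hindered alcohol.

**Step 12**
Reactants: 15 (the C6 epoxy ester with the primary triethylsilyl ether)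
Product: 16 (1R,3S)-1-[(2S,3R)-2-formyl-4-methylidene-5-oxooxolan-3-yl]-3-hydroxy-3,7-dimethyloct-6-en-1-yl (2S,3R)-2,3-dimethyloxirane-2-carboxylate
Conditions: (COCl)2, DMSO, CH2Cl2, −78 → −40 °C; Et3N; used crude
Reagents that add atoms: none
Why: Swern oxidation converts a primary triethylsilyl ether directly into the aldehyde (chlorosulfonium-mediated desilylation, then ylide fragmentation); the tertiary alcohol has no carbinol hydrogen and is unchanged.

**Step 13**
Reactants: 16 (the C9 aldehyde); 17 trimethyl phosphonoacetate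
Product: 18 methyl 2-(dimethoxyphosphoryl)-3-[(2S,3R)-3-{(1R,3S)-1-[(2S,3R)-2,3-dimethyloxirane-2-carbonyloxy]-3-hydroxy-3,7-dimethyloct-6-en-1-yl}-4-methylidene-5-oxooxolan-2-yl]prop-2-enoate (E/Z mixture)
Conditions: piperidine (20 mol %), AcOH (20 mol %), 4 Å molecular sieves, toluene, 45 °C
Reagents that add atoms: none
Why: Knoevenagel condensation through the iminium/Mannich pathway keeps the phosphonate (no HWE loss) and gives the doubly activated C9=C10 acceptor; alkene geometry is irrelevant for the next step.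

**Step 14**
Reactants: 18 (the alkylidene phosphonoacetate with prenyl terminus)
Product: 21 CNP0240298.1, via hydroxy aldehyde 19 (not isolated), via oxa-Michael adduct 20 (not isolated)
Conditions: O3 (1.05 equiv), pyridine (3 equiv), CH2Cl2, −78 °C; then MeCN (to 0.005 M), LiCl, DBU, 0 °C → rt
Reagents that add atoms: none
Why: Proposed new method: after selective ozonolysis of the electron-rich prenyl alkene, a stereoconvergent intramolecular oxa-Michael/Horner–Wadsworth–Emmons annulation in which the tertiary C4 hydroxyl adds reversibly (7-exo-trig) to the alkylidene phosphonoacetate to give both C9 epimers of the β-alkoxy phosphonate, but only the epimer with the C9–C10 bond cis to the C3 arm can bring its stabilized carbanion onto the C1 aldehyde, so irreversible phosphate elimination drains the equilibrium through that epimer and the one-atom oxygen bridge fixes C9 (R) relative to C4 while the ring forces the cis-in-ring C1=C10 enoate; the closest known reaction type is the intermolecular tandem oxa-Michael/HWE reaction of 2-phosphonoacrylates with hydroxy carbonyl compounds (2H-chromenes, dihydrofurans), not yet shown with a tertiary alcohol, for seven-membered rings or for a bridged bicycle.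

**Compound list**
1 | geraniol, (2E)-3,7-dimethylocta-2,6-dien-1-ol | CC(C)=CCC/C(C)=C/CO | starting material
2 | (2S,3S)-2,3-epoxygeraniol, [(2S,3S)-3-methyl-3-(4-methylpent-3-en-1-yl)oxiran-2-yl]methanol | OC[C@@H]1O[C@@]1(C)CCC=C(C)C | intermediate
3 | (3S)-3,7-dimethyloct-6-ene-1,3-diol | OCC[C@](O)(C)CCC=C(C)C | intermediate
4 | (3S)-3-hydroxy-3,7-dimethyloct-6-enal (fragment A) | O=CC[C@](O)(C)CCC=C(C)C | intermediate
5 | (R)-glycidol, [(2R)-oxiran-2-yl]methanol | OC[C@@H]1CO1 | starting material
6 | triethyl{[(2S)-oxiran-2-yl]methoxy}silane | CC[Si](CC)(CC)OC[C@@H]1CO1 | intermediate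
7 | (2S)-1-[(triethylsilyl)oxy]but-3-en-2-ol | C=C[C@H](O)CO[Si](CC)(CC)CC | intermediate
8 | 2-(bromomethyl)prop-2-enoic acid | OC(=O)C(=C)CBr | starting material
9 | (2S)-1-[(triethylsilyl)oxy]but-3-en-2-yl 2-(bromomethyl)prop-2-enoate | C=C[C@H](OC(=O)C(=C)CBr)CO[Si](CC)(CC)CC | intermediate
10 | (5S)-3-(bromomethyl)-5-{[(triethylsilyl)oxy]methyl}furan-2(5H)-one (fragment B) | O=C1O[C@H](CO[Si](CC)(CC)CC)C=C1CBr | intermediate
11 | tiglyl alcohol, (2E)-2-methylbut-2-en-1-ol | C/C=C(\C)CO | starting material
12 | [(2R,3R)-2,3-dimethyloxiran-2-yl]methanol | OC[C@@]1(C)O[C@@H]1C | intermediate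
13 | (2S,3R)-2,3-dimethyloxirane-2-carboxylic acid (fragment C) | OC(=O)[C@@]1(C)O[C@@H]1C | intermediate
14 | (4R,5S)-4-[(1S,3S)-1,3-dihydroxy-3,7-dimethyloct-6-en-1-yl]-3-methylidene-5-{[(triethylsilyl)oxy]methyl}oxolan-2-one (C6 is S, epimeric to the target) | C=C1C(=O)O[C@H](CO[Si](CC)(CC)CC)[C@H]1[C@@H](O)C[C@](O)(C)CCC=C(C)C | intermediate
15 | (1R,3S)-3-hydroxy-3,7-dimethyl-1-[(2S,3R)-4-methylidene-5-oxo-2-{[(triethylsilyl)oxy]methyl}oxolan-3-yl]oct-6-en-1-yl (2S,3R)-2,3-dimethyloxirane-2-carboxylate | C=C1C(=O)O[C@H](CO[Si](CC)(CC)CC)[C@H]1[C@H](OC(=O)[C@@]2(C)O[C@@H]2C)C[C@](O)(C)CCC=C(C)C | intermediate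
16 | (1R,3S)-1-[(2S,3R)-2-formyl-4-methylidene-5-oxooxolan-3-yl]-3-hydroxy-3,7-dimethyloct-6-en-1-yl (2S,3R)-2,3-dimethyloxirane-2-carboxylate | C=C1C(=O)O[C@H](C=O)[C@H]1[C@H](OC(=O)[C@@]2(C)O[C@@H]2C)C[C@](O)(C)CCC=C(C)C | intermediate
17 | trimethyl phosphonoacetate, methyl 2-(dimethoxyphosphoryl)acetate | COC(=O)CP(=O)(OC)OC | starting material
18 | alkylidene phosphonoacetate: 16 with the formyl group replaced by CH=C(CO2Me)P(O)(OMe)2 (E/Z mixture), C4 tertiary OH free, prenyl terminus | C=C1C(=O)O[C@H](C=C(C(=O)OC)P(=O)(OC)OC)[C@H]1[C@H](OC(=O)[C@@]2(C)O[C@@H]2C)C[C@](O)(C)CCC=C(C)C | intermediate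
19 | hydroxy aldehyde: 18 with the prenyl alkene cleaved to the C1 aldehyde (in equilibrium with its five-membered lactol) | C=C1C(=O)O[C@H](C=C(C(=O)OC)P(=O)(OC)OC)[C@H]1[C@H](OC(=O)[C@@]2(C)O[C@@H]2C)C[C@](O)(C)CCC=O | intermediate
20 | oxa-Michael adduct: 2,7-cis oxepane (C4–O–C9 closed, C9 as in 21) carrying CH(CO2Me)P(O)(OMe)2 on C9 and the 3-oxopropyl arm on C4, trans-fused to the methylene lactone | C=C1C(=O)O[C@H]2[C@H]1[C@H](OC(=O)[C@@]1(C)O[C@@H]1C)C[C@](C)(CCC=O)O[C@@H]2C(C(=O)OC)P(=O)(OC)OC | intermediate
21 | CNP0240298.1: (4S,6R,7R,8S,9R)-4,9-epoxy bridged cyclodec-1(10)-ene (11-oxabicyclo[4.4.1]undecene) with C10 CO2Me, C4 methyl, trans-fused 8,12-α-methylene-γ-lactone and C6 (2S,3R)-2,3-dimethyloxirane-2-carboxylate | C=C1C(=O)O[C@H]2[C@H]1[C@H](OC(=O)[C@@]1(C)O[C@@H]1C)C[C@]1(C)CCC=C(C(=O)OC)[C@H]2O1 | target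

**Step count and risks**
Total steps: 14. Longest linear sequence: 9 (steps 4, 5, 6, 7, 10, 11, 12, 13, 14, from (R)-glycidol).

Most likely to fail:

Step 14 (the proposed oxa-Michael/HWE annulation). Risks are slow addition of the tertiary hydroxyl, base-induced isomerization of the methylene lactone, and C8 epimerization through the γ-position of the acceptor. The fallback uses known chemistry, sets out from 18 and comes back at 21. Compound 18 is cyclized with Cs2CO3 in MeCN (intramolecular oxa-Michael) to the 2,7-cis oxepane phosphonate F4, the trans epimer being re-equilibrated with base and recycled. F4 is methylenated with aqueous formaldehyde and K2CO3 (HWE with formaldehyde) to the C9-alkoxy acrylate F5. F5 is then closed by ring-closing metathesis between the acrylate methylene and the prenyl group with the second-generation Grubbs catalyst in hot toluene, which gives 21 directly.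

Step 11 (Mitsunobu inversion). The alcohol is β-branched, elimination towards C6=C7 is possible, and the step relies on step 10 delivering the (6S) adduct. The fallback sets out from 14 (or any C6 epimer mixture from step 10) and comes back at 15. The secondary alcohol is oxidized with buffered Dess–Martin periodinane to the β-hydroxy ketone F1, which is used at once. F1 is reduced with Me4NBH(OAc)3 in MeCN/AcOH at −30 °C (hydroxyl-directed 1,3-anti reduction from the C4 carbinol) to the (6R) diol F2. F2 is esterified with 13 with retention under Yamaguchi conditions (2,4,6-trichlorobenzoyl chloride, Et3N, DMAP, toluene) to give 15.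

Step 13 (Knoevenagel condensation). The α-acyloxy aldehyde can epimerize at C8 via the enamine, and piperidine can add to the methylene lactone. The fallback sets out from 17 and 16 and comes back at 18. Compound 17 is C-silylated (LDA, Me3SiCl, THF, −78 °C) to methyl 2-(dimethoxyphosphoryl)-2-(trimethylsilyl)acetate F3. The lithium anion of F3 adds to 16 at −78 °C and undergoes Peterson elimination (Si–O rather than P–O) to give 18 without amine or acid catalysis.

**Further compounds**
F1 | step 11 | (4S,5S)-4-[(3S)-3-hydroxy-3,7-dimethyl-1-oxooct-6-en-1-yl]-3-methylidene-5-{[(triethylsilyl)oxy]methyl}oxolan-2-one | C=C1C(=O)O[C@H](CO[Si](CC)(CC)CC)[C@H]1C(=O)C[C@](O)(C)CCC=C(C)C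
F2 | step 11 | (4R,5S)-4-[(1R,3S)-1,3-dihydroxy-3,7-dimethyloct-6-en-1-yl]-3-methylidene-5-{[(triethylsilyl)oxy]methyl}oxolan-2-one (C6 epimer of 14) | C=C1C(=O)O[C@H](CO[Si](CC)(CC)CC)[C@H]1[C@H](O)C[C@](O)(C)CCC=C(C)C
F3 | step 13 | methyl 2-(dimethoxyphosphoryl)-2-(trimethylsilyl)acetate | COC(=O)C(P(=O)(OC)OC)[Si](C)(C)C
F4 | step 14 | 2,7-cis oxepane phosphonate: oxa-Michael adduct of 18 (C4–O–C9 closed, C9 as in 21, CH(CO2Me)P(O)(OMe)2 on C9, prenyl arm intact) | C=C1C(=O)O[C@H]2[C@H]1[C@H](OC(=O)[C@@]1(C)O[C@@H]1C)C[C@](C)(CCC=C(C)C)O[C@@H]2C(C(=O)OC)P(=O)(OC)OC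
F5 | step 14 | 2,7-cis oxepane acrylate: F4 with the phosphonoacetate carbon converted to C(=CH2)CO2Me | C=C1C(=O)O[C@H]2[C@H]1[C@H](OC(=O)[C@@]1(C)O[C@@H]1C)C[C@](C)(CCC=C(C)C)O[C@@H]2C(=C)C(=O)OC
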